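**Plan**

- Atom names: carotenoid numbering in each ring (C1 = CMe2, C2 = CH with the side chain, C5=C6 = ring alkene, C6 carries the polyene; primes for ring B); side chain = C2–CaH2–CbH=Cc.
- Cuts: C11=C12 and C11'=C12' (two Wittig reactions on the commercial C10 dialdehyde), C6–C7 in each half (Stille coupling of a ring enol triflate with a C6 stannyl dienol), Cb=Cc in each side chain, and C1–C2 in each ring.
- Feature used: in both rings the gem-dimethyl carbon C1 lies between C6 (a latent ketone) and the stereocentre C2, and C2 carries a CH2–C arm. One C1 methyl can therefore start as the CH2 of an isopropenyl ketone and C2 as the β-carbon of an enoate. Hydride delivery to that CH2 makes C1 a fully substituted enolate carbon, which closes the six-membered ring C1–C6 onto C2.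
- Forward: acyclic dienone ester (3 steps) → ring ketone by copper-hydride reductive Michael cyclisation → C5 methyl, C5=C6 enol triflate, side chain → C15 phosphonium salt, once for ring A (prenyl) and once with the antipodal ligand for ring B (protected diol arm); then C15 + C10 + C15 and desilylation.
- Stereochemistry: C2 (R) and C2' (S) are the only stereocentres; each is set in the ring closure by the chiral bisphospholane on copper and is never α to a carbonyl group afterwards. The polyene is all-E by Stille coupling with retention, Wittig reactions and thermal Z → E equilibration.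

Key step: step 4

Assumption: the sense of induction of the copper catalyst cannot be predicted with confidence. Whichever enantiomer of Ph-BPE delivers the (R)-ring is taken in step 4, and the other for the (S)-ring in step 12; the first run would show which is which.

Remark: Ph-BPE is 1,2-bis(2,5-diphenylphospholan-1-yl)ethane, trans in both phospholane rings. The two copper enolates are drawn with their ligand and numbered separately, because they are mirror-image complexes and therefore different compounds. In their SMILES each P→Cu dative bond is written as a single bond with formal charges on phosphorus and copper.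

**Route**

Step 1
Reactants: 1 glutaraldehyde (pentanedial, 50 wt % in water); 2 ethyl (triphenylphosphoranylidene)acetate
Product: 3 ethyl (2E)-7-oxohept-2-enoate
Conditions: 1 (3 equiv), 2 (1 equiv), CH2Cl2/H2O, rt
Reagents that add atoms: none
Why: Wittig olefination with a stabilised ylide should give the (E)-enoate, and the excess of dialdehyde limits double olefination.

Step 2
Reactants: 3 ethyl (2E)-7-oxohept-2-enoate
Product: 4 ethyl (2E)-7-hydroxy-8-methylnona-2,8-dienoate (racemic)
Conditions: CH2=C(CH3)MgBr (1.1 equiv), THF, −78 °C; aq. NH4Cl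
Reagents that add atoms: isopropenylmagnesium bromide, C=C(C)[Mg]Br
Why: Grignard 1,2-addition should be selective for the aldehyde over the conjugated ester at −78 °C; the racemic carbinol centre is removed in step 3.

Step 3
Reactants: 4 ethyl (2E)-7-hydroxy-8-methylnona-2,8-dienoate
Product: 5 ethyl (2E)-8-methyl-7-oxonona-2,8-dienoate
Conditions: Dess–Martin periodinane (1.2 equiv), CH2Cl2, 0 °C → rt
Reagents that add atoms: none
Why: Dess–Martin oxidation of the secondary allylic alcohol should give the α-methylene ketone under neutral conditions that leave the enoate untouched.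

Step 4
Reactants: 5 ethyl (2E)-8-methyl-7-oxonona-2,8-dienoate
Product: 8 ethyl 2-[(1R)-2,2-dimethyl-3-oxocyclohexyl]acetate, via copper enolate 6 (not isolated), via silyl ketene acetal 7 (not isolated)
Conditions: Cu(OAc)2·H2O (5 mol %), Ph-BPE (5.5 mol %, enantiomer giving the (1R) product), (EtO)2MeSiH (1.3 equiv), toluene, −20 °C, slow addition of 5; then aq. NH4F
Reagents that add atoms: none
Why: Proposed new method: the bisphospholane-bound monovalent copper hydride formed from Cu(OAc)2·H2O, Ph-BPE and the silane should deliver hydride only to the unsubstituted CH2 terminus of the isopropenyl ketone, the more electrophilic and less hindered of the two acceptors, which turns that CH2 into the second methyl group on C1 and gives the fully substituted, ligand-bound copper enolate 6 without regiochemical ambiguity; C1 of 6 then adds to the enoate β-carbon C2, and σ-bond metathesis of the resulting copper ester enolate with the silane releases silyl ketene acetal 7 and returns the copper hydride. The closest known reaction type is the copper-hydride-catalysed enantioselective reductive Michael cyclisation of substrates that hold two tethered α,β-unsaturated carbonyl groups (and the related reductive aldol cyclisation); new here is an α-branched enone as the hydride acceptor, so that the bond formed joins a quaternary to a tertiary carbon and the only new stereocentre lies on the acceptor. Ring A closes in the 6-exo-trig mode (C1 onto C2, tether C6–C5–C4–C3), with the ester carbonyl outside the ring. The C2 stereocentre is controlled by the C2-symmetric bisphospholane on copper, whose phenyl groups must distinguish the two chair-like transition states that offer the Re or the Si face of the (E)-enoate to the metal-bound enolate. The step needs chemoselective hydride delivery (secured by the reactivity gap between a terminal α-methylene ketone and a β-alkyl enoate), ring closure faster than silyl transfer to 6 or intermolecular Michael addition (secured by the six-membered intramolecular geometry, slow addition of 5 and dilution), and C- rather than O-attack (O-attack would be a reversible oxa-Michael addition, whereas C–C formation is made irreversible by silylation).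

Step 5
Reactants: 8 ethyl 2-[(1R)-2,2-dimethyl-3-oxocyclohexyl]acetate
Product: 10 ethyl 2-[(1R,4RS)-2,2,4-trimethyl-3-oxocyclohexyl]acetate, via lithium enolate 9 (not isolated)
Conditions: LiN(SiMe3)2 (1.05 equiv), THF, −78 °C; MeI (3 equiv), −78 → −40 °C
Reagents that add atoms: iodomethane, CI
Why: Enolate alkylation: the amide base should enolise the ketone at its only α-CH2 (C5, since C1 is quaternary) in preference to the less acidic ester, the low temperature keeps the ester enolate (from which a retro-Michael ring opening could start) from forming, and the C5 epimer mixture is of no consequence because C5 becomes sp2 in step 6.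

Step 6
Reactants: 10 ethyl 2-[(1R,4RS)-2,2,4-trimethyl-3-oxocyclohexyl]acetate
Product: 11 ethyl 2-[(1R)-2,2,4-trimethyl-3-{[(trifluoromethyl)sulfonyl]oxy}cyclohex-3-en-1-yl]acetate
Conditions: Tf2O (1.5 equiv), 2,6-di-tert-butyl-4-methylpyridine (2 equiv), CH2Cl2, 0 °C → rt
Reagents that add atoms: trifluoromethanesulfonic anhydride, O=S(=O)(OS(=O)(=O)C(F)(F)F)C(F)(F)F
Why: Enol triflate formation by O-sulfonylation of the ketone and loss of its single α-hydrogen (at C5) to the hindered pyridine should give the tetrasubstituted C5=C6 triflate; these conditions, free of strong base, are chosen because the ester would compete for an amide base.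

Step 7
Reactants: 11 ethyl 2-[(1R)-2,2,4-trimethyl-3-{[(trifluoromethyl)sulfonyl]oxy}cyclohex-3-en-1-yl]acetate
Product: 12 2-[(1R)-2,2,4-trimethyl-3-{[(trifluoromethyl)sulfonyl]oxy}cyclohex-3-en-1-yl]acetaldehyde
Conditions: i-Bu2AlH (1.1 equiv), CH2Cl2, −78 °C; MeOH, aq. KNaC4H4O6 (potassium sodium tartrate)
Reagents that add atoms: none
Why: Partial ester reduction with i-Bu2AlH at −78 °C should stop at the tetrahedral aluminium hemiacetal, which gives the aldehyde on work-up, while the enol triflate is inert.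

Step 8
Reactants: 12 2-[(1R)-2,2,4-trimethyl-3-{[(trifluoromethyl)sulfonyl]oxy}cyclohex-3-en-1-yl]acetaldehyde
Product: 13 (5R)-2,6,6-trimethyl-5-(3-methylbut-2-en-1-yl)cyclohex-1-en-1-yl trifluoromethanesulfonate
Conditions: i-PrPPh3I (1.3 equiv), n-BuLi (1.25 equiv), THF, 0 °C; then 12, −78 °C → rt
Reagents that add atoms: isopropyltriphenylphosphonium iodide, CC(C)[P+](c1ccccc1)(c1ccccc1)c1ccccc1.[I-]
Why: Wittig olefination with the non-stabilised isopropylidene ylide should build the Cb=Cc bond of the prenyl group (no E/Z issue) and leave the enol triflate untouched.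

Step 9
Reactants: 14 (2E)-3-methylpent-2-en-4-yn-1-ol
Product: 15 (2E,4E)-3-methyl-5-(tributylstannyl)penta-2,4-dien-1-ol
Conditions: Bu3SnH (1.1 equiv), PdCl2(PPh3)2 (2 mol %), THF, 0 °C → rt
Reagents that add atoms: tributyltin hydride, CCCC[SnH](CCCC)CCCC
Why: Palladium-catalysed syn-hydrostannylation of the terminal alkyne should place tin on the terminal carbon and give the (4E)-stannane (any internal regioisomer to be removed by chromatography), the (2E) geometry coming from 14.

Step 10
Reactants: 13 (5R)-2,6,6-trimethyl-5-(3-methylbut-2-en-1-yl)cyclohex-1-en-1-yl trifluoromethanesulfonate; 15 (2E,4E)-3-methyl-5-(tributylstannyl)penta-2,4-dien-1-ol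
Product: 16 (2E,4E)-3-methyl-5-[(5R)-2,6,6-trimethyl-5-(3-methylbut-2-en-1-yl)cyclohex-1-en-1-yl]penta-2,4-dien-1-ol
Conditions: Pd2(dba)3 (2.5 mol %), AsPh3 (20 mol %), NMP, 60 °C
Reagents that add atoms: none
Why: Stille coupling of the hindered tetrasubstituted enol triflate with the alkenylstannane should form C6–C7 with retention of the (E)-geometry, the weakly bound AsPh3 ligand in NMP being the usual choice for congested 2,6,6-trimethylcyclohexenyl triflates.

Step 11
Reactants: 16 (2E,4E)-3-methyl-5-[(5R)-2,6,6-trimethyl-5-(3-methylbut-2-en-1-yl)cyclohex-1-en-1-yl]penta-2,4-dien-1-ol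
Product: 17 {(2E,4E)-3-methyl-5-[(5R)-2,6,6-trimethyl-5-(3-methylbut-2-en-1-yl)cyclohex-1-en-1-yl]penta-2,4-dien-1-yl}triphenylphosphonium bromide
Conditions: PPh3·HBr (1.05 equiv), MeOH, rt, dark
Reagents that add atoms: triphenylphosphine hydrobromide, Br.P(c1ccccc1)(c1ccccc1)c1ccccc1
Why: SN1-type phosphonium salt formation: the weak acid should ionise the trienylic alcohol to a delocalised cation that PPh3 captures at the primary terminus (the standard entry to C15 Wittig salts), while the isolated prenyl alkene is not protonated.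

Step 12
Reactants: 5 ethyl (2E)-8-methyl-7-oxonona-2,8-dienoate
Product: 20 ethyl 2-[(1S)-2,2-dimethyl-3-oxocyclohexyl]acetate, via copper enolate 18 (not isolated), via silyl ketene acetal 19 (not isolated)
Conditions: Cu(OAc)2·H2O (5 mol %), Ph-BPE (5.5 mol %, enantiomer giving the (1S) product), (EtO)2MeSiH (1.3 equiv), toluene, −20 °C, slow addition of 5; then aq. NH4F
Reagents that add atoms: none
Why: Proposed new method: the same hydride-triggered sequence as in step 4 (hydride to the CH2 of the isopropenyl ketone, 6-exo-trig Michael closure of C1' onto C2', silyl transfer to give 19; closest known reaction type the copper-hydride-catalysed enantioselective reductive Michael cyclisation of tethered bis-acceptors) is run with the antipodal bisphospholane, so that it passes through copper enolate 18, the mirror image of the complex of step 4, the other face of the enoate is attacked and C2' should be set as (S).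

Step 13
Reactants: 20 ethyl 2-[(1S)-2,2-dimethyl-3-oxocyclohexyl]acetate
Product: 22 ethyl 2-[(1S,4RS)-2,2,4-trimethyl-3-oxocyclohexyl]acetate, via lithium enolate 21 (not isolated)
Conditions: LiN(SiMe3)2 (1.05 equiv), THF, −78 °C; MeI (3 equiv), −78 → −40 °C
Reagents that add atoms: iodomethane, CI
Why: Enolate alkylation as in step 5, at the only enolisable ketone position C5'; the epimer mixture at C5' is of no consequence.

Step 14
Reactants: 22 ethyl 2-[(1S,4RS)-2,2,4-trimethyl-3-oxocyclohexyl]acetate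
Product: 23 ethyl 2-[(1S)-2,2,4-trimethyl-3-{[(trifluoromethyl)sulfonyl]oxy}cyclohex-3-en-1-yl]acetate
Conditions: Tf2O (1.5 equiv), 2,6-di-tert-butyl-4-methylpyridine (2 equiv), CH2Cl2, 0 °C → rt
Reagents that add atoms: trifluoromethanesulfonic anhydride, O=S(=O)(OS(=O)(=O)C(F)(F)F)C(F)(F)F
Why: Enol triflate formation as in step 6, regiochemistry fixed by the single α-hydrogen.

Step 15
Reactants: 23 ethyl 2-[(1S)-2,2,4-trimethyl-3-{[(trifluoromethyl)sulfonyl]oxy}cyclohex-3-en-1-yl]acetate
Product: 24 2-[(1S)-2,2,4-trimethyl-3-{[(trifluoromethyl)sulfonyl]oxy}cyclohex-3-en-1-yl]acetaldehyde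
Conditions: i-Bu2AlH (1.1 equiv), CH2Cl2, −78 °C; MeOH, aq. KNaC4H4O6 (potassium sodium tartrate)
Reagents that add atoms: none
Why: Partial ester reduction with i-Bu2AlH as in step 7.

Step 16
Reactants: 24 2-[(1S)-2,2,4-trimethyl-3-{[(trifluoromethyl)sulfonyl]oxy}cyclohex-3-en-1-yl]acetaldehyde; 25 dimethyl malonate
Product: 26 dimethyl 2-{2-[(1S)-2,2,4-trimethyl-3-{[(trifluoromethyl)sulfonyl]oxy}cyclohex-3-en-1-yl]ethylidene}propanedioate
Conditions: piperidine (10 mol %), AcOH (10 mol %), 4 Å molecular sieves, toluene, rt → 40 °C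
Reagents that add atoms: none
Why: Knoevenagel condensation should install Cb=Cc together with both future hydroxymethyl carbons; the stereocentre is β to the aldehyde carbonyl and cannot epimerise.

Step 17
Reactants: 26 dimethyl 2-{2-[(1S)-2,2,4-trimethyl-3-{[(trifluoromethyl)sulfonyl]oxy}cyclohex-3-en-1-yl]ethylidene}propanedioate
Product: 27 (5S)-5-[4-hydroxy-3-(hydroxymethyl)but-2-en-1-yl]-2,6,6-trimethylcyclohex-1-en-1-yl trifluoromethanesulfonate
Conditions: i-Bu2AlH (5 equiv), CH2Cl2, −78 → 0 °C; aq. KNaC4H4O6 (potassium sodium tartrate)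
Reagents that add atoms: none
Why: Ester reduction: i-Bu2AlH in a non-coordinating solvent should reduce both esters of the alkylidene malonate in the 1,2-sense to the 2-alkylidene-1,3-diol, the enol triflate being stable to this reagent.

Step 18
Reactants: 27 (5S)-5-[4-hydroxy-3-(hydroxymethyl)but-2-en-1-yl]-2,6,6-trimethylcyclohex-1-en-1-yl trifluoromethanesulfonate
Product: 28 (5S)-5-{4-[tert-butyl(diphenyl)silyl]oxy-3-({[tert-butyl(diphenyl)silyl]oxy}methyl)but-2-en-1-yl}-2,6,6-trimethylcyclohex-1-en-1-yl trifluoromethanesulfonate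
Conditions: TBDPSCl (2.4 equiv), imidazole (5 equiv), DMF, rt
Reagents that add atoms: tert-butyl(chloro)diphenylsilane, CC(C)(C)[Si](Cl)(c1ccccc1)c1ccccc1
Why: Silylation of both primary allylic hydroxyl groups as tert-butyldiphenylsilyl ethers, which should withstand the Stille coupling, the weakly acidic phosphonium salt formation and methoxide.

Step 19
Reactants: 28 (5S)-5-{4-[tert-butyl(diphenyl)silyl]oxy-3-({[tert-butyl(diphenyl)silyl]oxy}methyl)but-2-en-1-yl}-2,6,6-trimethylcyclohex-1-en-1-yl trifluoromethanesulfonate; 15 (2E,4E)-3-methyl-5-(tributylstannyl)penta-2,4-dien-1-ol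
Product: 29 (2E,4E)-5-[(5S)-5-{4-[tert-butyl(diphenyl)silyl]oxy-3-({[tert-butyl(diphenyl)silyl]oxy}methyl)but-2-en-1-yl}-2,6,6-trimethylcyclohex-1-en-1-yl]-3-methylpenta-2,4-dien-1-ol
Conditions: Pd2(dba)3 (2.5 mol %), AsPh3 (20 mol %), NMP, 60 °C
Reagents that add atoms: none
Why: Stille coupling as in step 10 should form C6'–C7' with retention of geometry; the allylic silyl ethers are not ionised by zerovalent palladium.

Step 20
Reactants: 29 (2E,4E)-5-[(5S)-5-{4-[tert-butyl(diphenyl)silyl]oxy-3-({[tert-butyl(diphenyl)silyl]oxy}methyl)but-2-en-1-yl}-2,6,6-trimethylcyclohex-1-en-1-yl]-3-methylpenta-2,4-dien-1-ol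
Product: 30 {(2E,4E)-5-[(5S)-5-{4-[tert-butyl(diphenyl)silyl]oxy-3-({[tert-butyl(diphenyl)silyl]oxy}methyl)but-2-en-1-yl}-2,6,6-trimethylcyclohex-1-en-1-yl]-3-methylpenta-2,4-dien-1-yl}triphenylphosphonium bromide
Conditions: PPh3·HBr (1.05 equiv), CH2Cl2, 0 °C → rt, dark
Reagents that add atoms: triphenylphosphine hydrobromide, Br.P(c1ccccc1)(c1ccccc1)c1ccccc1
Why: SN1-type phosphonium salt formation as in step 11, run without methanol so that the silyl ethers are not solvolysed.

Step 21
Reactants: 17 {(2E,4E)-3-methyl-5-[(5R)-2,6,6-trimethyl-5-(3-methylbut-2-en-1-yl)cyclohex-1-en-1-yl]penta-2,4-dien-1-yl}triphenylphosphonium bromide; 31 (2E,4E,6E)-2,7-dimethylocta-2,4,6-trienedial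
Product: 33 (2E,4E,6E,8E,10E,12E)-2,7,11-trimethyl-13-[(5R)-2,6,6-trimethyl-5-(3-methylbut-2-en-1-yl)cyclohex-1-en-1-yl]trideca-2,4,6,8,10,12-hexaenal, via phosphonium ylide 32 (not isolated)
Conditions: 31 (3 equiv), NaOMe (1.2 equiv), CH2Cl2/MeOH, 0 °C → rt, dark; then heptane, 80 °C (Z → E)
Reagents that add atoms: none
Why: Wittig reaction of the semi-stabilised C15 ylide with an excess of the symmetrical C10 dialdehyde should give the mono-olefination product, and heating should equilibrate the new C11=C12 bond to the more stable (E)-isomer.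

Step 22
Reactants: 30 {(2E,4E)-5-[(5S)-5-{4-[tert-butyl(diphenyl)silyl]oxy-3-({[tert-butyl(diphenyl)silyl]oxy}methyl)but-2-en-1-yl}-2,6,6-trimethylcyclohex-1-en-1-yl]-3-methylpenta-2,4-dien-1-yl}triphenylphosphonium bromide; 33 (2E,4E,6E,8E,10E,12E)-2,7,11-trimethyl-13-[(5R)-2,6,6-trimethyl-5-(3-methylbut-2-en-1-yl)cyclohex-1-en-1-yl]trideca-2,4,6,8,10,12-hexaenal
Product: 35 all-E (2R,2'S)-2-(3-methylbut-2-en-1-yl)-2'-{4-[tert-butyl(diphenyl)silyl]oxy-3-({[tert-butyl(diphenyl)silyl]oxy}methyl)but-2-en-1-yl}-β,β-carotene, via phosphonium ylide 34 (not isolated)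
Conditions: NaOMe (1.5 equiv), CH2Cl2/MeOH, rt, dark, argon; then heptane, 80 °C (Z → E)
Reagents that add atoms: none
Why: The second Wittig reaction should join the C25 aldehyde and the ring B ylide at C11'=C12' to complete the C50 chain, thermal equilibration giving the all-E polyene while the silyl ethers are stable to methoxide.

Step 23
Reactants: 35 all-E (2R,2'S)-2-(3-methylbut-2-en-1-yl)-2'-{4-[tert-butyl(diphenyl)silyl]oxy-3-({[tert-butyl(diphenyl)silyl]oxy}methyl)but-2-en-1-yl}-β,β-carotene
Product: 36 all-E (2R,2'S)-2-(3-methylbut-2-en-1-yl)-2'-[4-hydroxy-3-(hydroxymethyl)but-2-en-1-yl]-β,β-carotene (target)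
Conditions: Bu4NF (3 equiv), AcOH (3 equiv), THF, rt, dark, argon
Reagents that add atoms: none
Why: Fluoride-mediated desilylation under acetic-acid-buffered conditions should free the diol without exposing the polyene to acid.

**Compound list**

1 | glutaraldehyde (pentanedial) | O=CCCCC=O | starting material
2 | ethyl (triphenylphosphoranylidene)acetate | CCOC(=O)C=P(c1ccccc1)(c1ccccc1)c1ccccc1 | starting material
3 | ethyl (2E)-7-oxohept-2-enoate | CCOC(=O)/C=C/CCCC=O | intermediate
4 | ethyl (2E)-7-hydroxy-8-methylnona-2,8-dienoate (racemic) | CCOC(=O)/C=C/CCCC(O)C(C)=C | intermediate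
5 | ethyl (2E)-8-methyl-7-oxonona-2,8-dienoate | CCOC(=O)/C=C/CCCC(=O)C(C)=C | intermediate
6 | monovalent-copper enolate of 5 after hydride addition, bound to one enantiomer of Ph-BPE (configuration of the ligand not encoded in the SMILES of 6 or 18): [1,2-bis(trans-2,5-diphenylphospholan-1-yl)ethane]Cu–OC(=CMe2)(CH2)3CH=CHCO2Et | CCOC(=O)/C=C/CCCC(O[Cu-2]1[P+]2(CC[P+]13C(c4ccccc4)CCC3c3ccccc3)C(c3ccccc3)CCC2c2ccccc2)=C(C)C | intermediate
7 | (3R)-3-{2-[diethoxy(methyl)silyl]oxy-2-ethoxyethenyl}-2,2-dimethylcyclohexan-1-one | CCOC(O[Si](C)(OCC)OCC)=C[C@H]1CCCC(=O)C1(C)C | intermediate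
8 | ethyl 2-[(1R)-2,2-dimethyl-3-oxocyclohexyl]acetate | CCOC(=O)C[C@H]1CCCC(=O)C1(C)C | intermediate
9 | lithium (5R)-5-(2-ethoxy-2-oxoethyl)-6,6-dimethylcyclohex-1-en-1-olate | CCOC(=O)C[C@H]1CCC=C(O[Li])C1(C)C | intermediate
10 | ethyl 2-[(1R,4RS)-2,2,4-trimethyl-3-oxocyclohexyl]acetate | CCOC(=O)C[C@H]1CCC(C)C(=O)C1(C)C | intermediate
11 | ethyl 2-[(1R)-2,2,4-trimethyl-3-{[(trifluoromethyl)sulfonyl]oxy}cyclohex-3-en-1-yl]acetate | CCOC(=O)C[C@H]1CCC(C)=C(OS(=O)(=O)C(F)(F)F)C1(C)C | intermediate
12 | 2-[(1R)-2,2,4-trimethyl-3-{[(trifluoromethyl)sulfonyl]oxy}cyclohex-3-en-1-yl]acetaldehyde | O=CC[C@H]1CCC(C)=C(OS(=O)(=O)C(F)(F)F)C1(C)C | intermediate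
13 | (5R)-2,6,6-trimethyl-5-(3-methylbut-2-en-1-yl)cyclohex-1-en-1-yl trifluoromethanesulfonate | CC(C)=CC[C@H]1CCC(C)=C(OS(=O)(=O)C(F)(F)F)C1(C)C | intermediate
14 | (2E)-3-methylpent-2-en-4-yn-1-ol | C#C/C(C)=C/CO | starting material
15 | (2E,4E)-3-methyl-5-(tributylstannyl)penta-2,4-dien-1-ol | CCCC[Sn](CCCC)(CCCC)/C=C/C(C)=C/CO | intermediate
16 | (2E,4E)-3-methyl-5-[(5R)-2,6,6-trimethyl-5-(3-methylbut-2-en-1-yl)cyclohex-1-en-1-yl]penta-2,4-dien-1-ol | CC(C)=CC[C@H]1CCC(C)=C(/C=C/C(C)=C/CO)C1(C)C | intermediate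
17 | {(2E,4E)-3-methyl-5-[(5R)-2,6,6-trimethyl-5-(3-methylbut-2-en-1-yl)cyclohex-1-en-1-yl]penta-2,4-dien-1-yl}triphenylphosphonium bromide | CC(C)=CC[C@H]1CCC(C)=C(/C=C/C(C)=C/C[P+](c2ccccc2)(c2ccccc2)c2ccccc2)C1(C)C.[Br-] | intermediate
18 | monovalent-copper enolate of 5 after hydride addition, bound to the other enantiomer of Ph-BPE (mirror image of 6): [1,2-bis(trans-2,5-diphenylphospholan-1-yl)ethane]Cu–OC(=CMe2)(CH2)3CH=CHCO2Et | CCOC(=O)/C=C/CCCC(O[Cu-2]1[P+]2(CC[P+]13C(c4ccccc4)CCC3c3ccccc3)C(c3ccccc3)CCC2c2ccccc2)=C(C)C | intermediate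
19 | (3S)-3-{2-[diethoxy(methyl)silyl]oxy-2-ethoxyethenyl}-2,2-dimethylcyclohexan-1-one | CCOC(O[Si](C)(OCC)OCC)=C[C@@H]1CCCC(=O)C1(C)C | intermediate
20 | ethyl 2-[(1S)-2,2-dimethyl-3-oxocyclohexyl]acetate | CCOC(=O)C[C@@H]1CCCC(=O)C1(C)C | intermediate
21 | lithium (5S)-5-(2-ethoxy-2-oxoethyl)-6,6-dimethylcyclohex-1-en-1-olate | CCOC(=O)C[C@@H]1CCC=C(O[Li])C1(C)C | intermediate
22 | ethyl 2-[(1S,4RS)-2,2,4-trimethyl-3-oxocyclohexyl]acetate | CCOC(=O)C[C@@H]1CCC(C)C(=O)C1(C)C | intermediate
23 | ethyl 2-[(1S)-2,2,4-trimethyl-3-{[(trifluoromethyl)sulfonyl]oxy}cyclohex-3-en-1-yl]acetate | CCOC(=O)C[C@@H]1CCC(C)=C(OS(=O)(=O)C(F)(F)F)C1(C)C | intermediate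
24 | 2-[(1S)-2,2,4-trimethyl-3-{[(trifluoromethyl)sulfonyl]oxy}cyclohex-3-en-1-yl]acetaldehyde | O=CC[C@@H]1CCC(C)=C(OS(=O)(=O)C(F)(F)F)C1(C)C | intermediate
25 | dimethyl malonate | COC(=O)CC(=O)OC | starting material
26 | dimethyl 2-{2-[(1S)-2,2,4-trimethyl-3-{[(trifluoromethyl)sulfonyl]oxy}cyclohex-3-en-1-yl]ethylidene}propanedioate | COC(=O)C(=CC[C@@H]1CCC(C)=C(OS(=O)(=O)C(F)(F)F)C1(C)C)C(=O)OC | intermediate
27 | (5S)-5-[4-hydroxy-3-(hydroxymethyl)but-2-en-1-yl]-2,6,6-trimethylcyclohex-1-en-1-yl trifluoromethanesulfonate | OCC(CO)=CC[C@@H]1CCC(C)=C(OS(=O)(=O)C(F)(F)F)C1(C)C | intermediate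
28 | (5S)-5-{4-[tert-butyl(diphenyl)silyl]oxy-3-({[tert-butyl(diphenyl)silyl]oxy}methyl)but-2-en-1-yl}-2,6,6-trimethylcyclohex-1-en-1-yl trifluoromethanesulfonate | CC(C)(C)[Si](c1ccccc1)(c1ccccc1)OCC(CO[Si](c1ccccc1)(c1ccccc1)C(C)(C)C)=CC[C@@H]1CCC(C)=C(OS(=O)(=O)C(F)(F)F)C1(C)C | intermediate
29 | (2E,4E)-5-[(5S)-5-{4-[tert-butyl(diphenyl)silyl]oxy-3-({[tert-butyl(diphenyl)silyl]oxy}methyl)but-2-en-1-yl}-2,6,6-trimethylcyclohex-1-en-1-yl]-3-methylpenta-2,4-dien-1-ol | CC(C)(C)[Si](c1ccccc1)(c1ccccc1)OCC(CO[Si](c1ccccc1)(c1ccccc1)C(C)(C)C)=CC[C@@H]1CCC(C)=C(/C=C/C(C)=C/CO)C1(C)C | intermediate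
30 | {(2E,4E)-5-[(5S)-5-{4-[tert-butyl(diphenyl)silyl]oxy-3-({[tert-butyl(diphenyl)silyl]oxy}methyl)but-2-en-1-yl}-2,6,6-trimethylcyclohex-1-en-1-yl]-3-methylpenta-2,4-dien-1-yl}triphenylphosphonium bromide | CC(C)(C)[Si](c1ccccc1)(c1ccccc1)OCC(CO[Si](c1ccccc1)(c1ccccc1)C(C)(C)C)=CC[C@@H]1CCC(C)=C(/C=C/C(C)=C/C[P+](c2ccccc2)(c2ccccc2)c2ccccc2)C1(C)C.[Br-] | intermediate
31 | (2E,4E,6E)-2,7-dimethylocta-2,4,6-trienedial | O=C/C(C)=C/C=C/C=C(C)/C=O | starting material
32 | phosphonium ylide of 17, {(2E,4E)-3-methyl-5-[(5R)-2,6,6-trimethyl-5-(3-methylbut-2-en-1-yl)cyclohex-1-en-1-yl]penta-2,4-dien-1-ylidene}triphenylphosphorane | CC(C)=CC[C@H]1CCC(C)=C(/C=C/C(C)=C/C=P(c2ccccc2)(c2ccccc2)c2ccccc2)C1(C)C | intermediate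
33 | (2E,4E,6E,8E,10E,12E)-2,7,11-trimethyl-13-[(5R)-2,6,6-trimethyl-5-(3-methylbut-2-en-1-yl)cyclohex-1-en-1-yl]trideca-2,4,6,8,10,12-hexaenal | CC(C)=CC[C@H]1CCC(C)=C(/C=C/C(C)=C/C=C/C(C)=C/C=C/C=C(C)/C=O)C1(C)C | intermediate
34 | phosphonium ylide of 30, {(2E,4E)-5-[(5S)-5-{4-[tert-butyl(diphenyl)silyl]oxy-3-({[tert-butyl(diphenyl)silyl]oxy}methyl)but-2-en-1-yl}-2,6,6-trimethylcyclohex-1-en-1-yl]-3-methylpenta-2,4-dien-1-ylidene}triphenylphosphorane | CC(C)(C)[Si](c1ccccc1)(c1ccccc1)OCC(CO[Si](c1ccccc1)(c1ccccc1)C(C)(C)C)=CC[C@@H]1CCC(C)=C(/C=C/C(C)=C/C=P(c2ccccc2)(c2ccccc2)c2ccccc2)C1(C)C | intermediate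
35 | all-E (2R,2'S)-2-(3-methylbut-2-en-1-yl)-2'-{4-[tert-butyl(diphenyl)silyl]oxy-3-({[tert-butyl(diphenyl)silyl]oxy}methyl)but-2-en-1-yl}-β,β-carotene | CC(C)=CC[C@H]1CCC(C)=C(/C=C/C(C)=C/C=C/C(C)=C/C=C/C=C(C)/C=C/C=C(C)/C=C/C2=C(C)CC[C@@H](CC=C(CO[Si](c3ccccc3)(c3ccccc3)C(C)(C)C)CO[Si](c3ccccc3)(c3ccccc3)C(C)(C)C)C2(C)C)C1(C)C | intermediate
36 | all-E (2R,2'S)-2-(3-methylbut-2-en-1-yl)-2'-[4-hydroxy-3-(hydroxymethyl)but-2-en-1-yl]-β,β-carotene | CC(C)=CC[C@H]1CCC(C)=C(/C=C/C(C)=C/C=C/C(C)=C/C=C/C=C(C)/C=C/C=C(C)/C=C/C2=C(C)CC[C@@H](CC=C(CO)CO)C2(C)C)C1(C)C | target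

**Step count and risks**

Total: 23 steps. Longest linear sequence: 14 steps (steps 1–3, 12–20, 22 and 23).

Steps most likely to fail:

1. Step 4 (Proposed new method). What may go wrong: silyl transfer to the copper enolate before ring closure (plain conjugate reduction), intermolecular Michael addition, or weak facial discrimination of the enoate. The fallback sets out from 5 and comes back at 8. RhCl(PPh3)3-catalysed 1,4-hydrosilylation of the enone of 5 with Et3SiH should give the regio-defined silyl enol ether ethyl (2E)-8-methyl-7-(triethylsilyloxy)nona-2,7-dienoate F1. TiCl4 in CH2Cl2 at −78 °C then closes the same C1–C2 bond by an intramolecular Mukaiyama–Michael addition to give the racemic keto ester. Preparative chromatography on a chiral stationary phase separates it into 8 and its antipode 20; the route consumes both antipodes, so the resolution discards nothing.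

2. Step 12 (Proposed new method). What may go wrong: the same processes as in step 4, in the antipodal series. The fallback sets out from 5 and comes back at 20. The racemic keto ester is made through the silyl enol ether ethyl (2E)-8-methyl-7-(triethylsilyloxy)nona-2,7-dienoate F1 as above and saponified with LiOH. The racemic acid is resolved classically by crystallisation of its diastereomeric salts with (R)- or (S)-1-phenylethylamine, which gives 2-[(1S)-2,2-dimethyl-3-oxocyclohexyl]acetic acid F2 and, from the mother liquor with the other amine, 2-[(1R)-2,2-dimethyl-3-oxocyclohexyl]acetic acid F3. Esterification (EtOH, cat. H2SO4) converts F2 into 20 (and F3 into 8).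

3. Step 6. What may go wrong: slow O-sulfonylation of the very hindered carbonyl group and acid-promoted decomposition before the α-hydrogen is lost. The fallback sets out from 10 and comes back at 13; it removes the ester first so that a strong-base triflation can be used. LiAlH4 reduces both carbonyl groups of 10 to (3R)-3-(2-hydroxyethyl)-2,2,6-trimethylcyclohexan-1-ol F4. Swern oxidation gives 2-[(1R)-2,2,4-trimethyl-3-oxocyclohexyl]acetaldehyde F5. The isopropylidene ylide of step 8 reacts only with the aldehyde to give (3R)-2,2,6-trimethyl-3-(3-methylbut-2-en-1-yl)cyclohexan-1-one F6. The ketone is then enolised at its single α-hydrogen with LiN(i-Pr)2 and trapped with PhNTf2 to give 13.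

**Further compounds**

F1 | step 4 | ethyl (2E)-8-methyl-7-(triethylsilyloxy)nona-2,7-dienoate | CCOC(=O)/C=C/CCCC(O[Si](CC)(CC)CC)=C(C)C
F2 | step 12 | 2-[(1S)-2,2-dimethyl-3-oxocyclohexyl]acetic acid | OC(=O)C[C@@H]1CCCC(=O)C1(C)C
F3 | step 12 | 2-[(1R)-2,2-dimethyl-3-oxocyclohexyl]acetic acid | OC(=O)C[C@H]1CCCC(=O)C1(C)C
F4 | step 6 | (3R)-3-(2-hydroxyethyl)-2,2,6-trimethylcyclohexan-1-ol (mixture at C1 and C6) | OCC[C@H]1CCC(C)C(O)C1(C)C
F5 | step 6 | 2-[(1R)-2,2,4-trimethyl-3-oxocyclohexyl]acetaldehyde (mixture at C4) | O=CC[C@H]1CCC(C)C(=O)C1(C)C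
F6 | step 6 | (3R)-2,2,6-trimethyl-3-(3-methylbut-2-en-1-yl)cyclohexan-1-one (mixture at C6) | CC(C)=CC[C@H]1CCC(C)C(=O)C1(C)C
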